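**Plan**

1. Numbering: seven-membered ring C1 (ester carbinol), C2 (CH2), C3 (methyl-bearing alkene carbon), C4 (alkene CH), C5 (ketone), C6 (quaternary, methyl), C10 (ring-fusion CH); five-membered ring C6, C7, C8, C9 (isopropyl carbinol), C10.
2. Enabling feature: the C5 ketone with its α-carbons C4 and C6 is an oxyallyl three-carbon unit, and C10–C1–C2–C3, oxygenated at C1, is a 2-oxygenated diene. Both lie in the seven-membered ring and are tied together by C7–C8–C9 of the five-membered ring, so a (4+3) union closes both rings.
3. Cuts: the vanillate C–O bond at C1; C3=C4 and the C1 carbinol back to a C5 ketone and a C1 enol silane; then C6–C10 and C3–C4 together to one open C15 chain; finally C1–C2 (propenyl unit) and C5–C6 (two-carbon chloroketone homologation) back to the ozonolysis product of terpinen-4-ol.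
4. Forward: the chain is built first (C1, C6–C10, the C6 methyl and the isopropyl group from terpinen-4-ol; C2, C3 and its methyl from bromopropene; C4 and C5 from 1,1-dichloroethane). Both rings then close in one operation, and the ester, the C3=C4 alkene and the free hydroxyls are set last.
5. Stereochemistry: C9 comes from (S)-terpinen-4-ol; C10 and C6 are set relative to C9 in the ring-forming step (allylic strain, trans fusion); C1 is set by hydride attack anti to the angular methyl group.

Key step: step 7

Assumption: (S)-(+)-terpinen-4-ol is used in high enantiomeric purity; C9 is never broken, so the enantiomeric purity of the target equals that of this starting material.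

**Route**

Step 1
Reactants: 1 (S)-(+)-terpinen-4-ol
Product: 2 (S)-terpinen-4-ol triethylsilyl ether
Conditions: TESOTf, 2,6-lutidine, CH2Cl2, −78 → 0 °C
Reagents that add atoms: triethylsilyl trifluoromethanesulfonate (TESOTf), CC[Si](CC)(CC)OS(=O)(=O)C(F)(F)F
Why: Silyl ether formation from a tertiary alcohol with a silyl triflate and a hindered pyridine base is routine and masks the C9 hydroxyl, which would otherwise form a lactol with the C6 ketone or suffer retro-aldol cleavage after ozonolysis, and no stereocentre is touched.

Step 2
Reactants: 2 (S)-terpinen-4-ol triethylsilyl ether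
Product: 4 (3S)-6-oxo-3-(propan-2-yl)-3-(triethylsilyloxy)heptanal, via ozonide 3 (not isolated)
Conditions: O3, CH2Cl2, −78 °C; then PPh3, −78 °C → rt
Reagents that add atoms: ozone, [O-][O+]=O
Why: Ozonolysis with reductive work-up cleaves the only alkene to the methyl ketone (future C6) and the aldehyde (future C1) without touching C9, the ozonide 3 being reduced by the phosphine.

Step 3
Reactants: 4 (3S)-6-oxo-3-(propan-2-yl)-3-(triethylsilyloxy)heptanal; 5 (E)-1-bromoprop-1-ene
Product: 6 (5S,8E)-7-hydroxy-5-(propan-2-yl)-5-(triethylsilyloxy)dec-8-en-2-one (both C7 epimers)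
Conditions: CrCl2 (4 equiv), NiCl2 (2 mol%), DMF, 25 °C
Reagents that add atoms: none
Why: The Nozaki–Hiyama–Kishi reaction adds the alkenylchromium reagent to the aldehyde only, spares the methyl ketone and the base-sensitive β-silyloxy aldehyde and keeps the E geometry, while the new carbinol (C1) forms as both epimers, which does not matter because it is oxidised in step 5.

Step 4
Reactants: 6 (5S,8E)-7-hydroxy-5-(propan-2-yl)-5-(triethylsilyloxy)dec-8-en-2-one; 7 1,1-dichloroethane
Product: 10 tertiary α-chloro methyl ketone allylic alcohol, via dichloro dialkoxide 8 (not isolated), via chloro-oxirane 9 (not isolated)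
Conditions: 7 (2.4 equiv), n-BuLi (2.3 equiv), THF/Et2O/pentane, −105 °C; add 6, −105 → −78 °C; then → 25 °C; aq. NH4Cl
Reagents that add atoms: none
Why: Carbenoid homologation of the Köbrich type, in which (1,1-dichloroethyl)lithium adds to the ketone (the first equivalent only deprotonates the hydroxyl), the tertiary alkoxide 8 closes to the chloro-oxirane 9 on warming and 9 opens at its tertiary carbon with 1,2-shift of chlorine to the tertiary α-chloro methyl ketone, so that C6 forms as both epimers, which both ionise in step 7.

Step 5
Reactants: 10 tertiary α-chloro methyl ketone allylic alcohol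
Product: 11 (6S,9E)-3-chloro-3-methyl-6-(propan-2-yl)-6-(triethylsilyloxy)undec-9-ene-2,8-dione (C3 epimers)
Conditions: Dess–Martin periodinane, NaHCO3, CH2Cl2, 0 °C → rt
Reagents that add atoms: none
Why: Dess–Martin oxidation of a secondary allylic alcohol to the enone is mild and buffered, so the tertiary α-chloroketone and the silyl ether should survive, and the two carbinol epimers converge.

Step 6
Reactants: 11 chloro enedione
Product: 13 bis(triethylsilyl enol ether) with tertiary allylic chloride, via dilithium bis-enolate 12 (not isolated)
Conditions: LDA (LiN(i-Pr)2, 2.4 equiv), THF, −78 °C (11 added to the base); TESOTf (3 equiv), −78 °C; Et3N, aq. NaHCO3; used at once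
Reagents that add atoms: triethylsilyl trifluoromethanesulfonate (TESOTf), CC[Si](CC)(CC)OS(=O)(=O)C(F)(F)F
Why: Kinetic double enolate formation and O-silylation, in which the chloroketone can only enolise toward its methyl group (C4) and the enone is deprotonated at the α′ carbon C10 to the cross-conjugated dienolate, so one operation makes both the 2-silyloxyallyl chloride and the 2-silyloxydiene, the C10=C1 enol ether being expected with C9 cis to oxygen because the bulky C9 group avoids the propenyl group.

Step 7
Reactants: 13 bis(triethylsilyl enol ether) with tertiary allylic chloride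
Product: 16 trans-fused hydroazulen-5-one C1 triethylsilyl enol ether, via silyloxyallyl cation 14 (not isolated), via cyclopentyl oxocarbenium ion 15 (not isolated)
Conditions: AgOTf (AgOSO2CF3, 1.5 equiv), 2,6-di-tert-butyl-4-methylpyridine (0.5 equiv), 4 Å molecular sieves, CH2Cl2, −78 °C (slow addition of 13), → −40 °C; pyridine/MeOH at −78 °C, aq. NaHCO3
Reagents that add atoms: none
Why: Silver ion abstracts the tertiary allylic chloride of 13 to give the 2-silyloxyallyl cation 14 (C4–C5–C6), whose tertiary terminus C6 is attacked by C10, the nucleophilic end of the tethered 2-silyloxydiene, to give cation 15; the enol silane carbon C4 then adds to C3 of the silyloxy-stabilised allyl cation C1–C2–C3 and triflate takes the silyl group from O5, a net (4+3) cycloaddition. The closest known reaction type is the intramolecular (4+3) cycloaddition of oxyallyl cations with tethered dienes, with the cation generated in the silver-assisted way known for 2-(trialkylsilyloxy)allyl chlorides. The five-membered ring closes in a 5-exo mode (C6–C10) and the seven-membered ring in a 7-endo mode onto the allyl cation (C3–C4). C10 is set relative to C9 by allylic strain (tether perpendicular to the enol ether plane, silyloxy group in the plane, isopropyl anti to the incoming C6), so the C1 arm should end cis to the C9 oxygen; C6 is set by the preference of the two oxygenated π-arms to lie trans across the forming C6–C10 bond, which should give the trans ring fusion with the methyl group cis to the C9 oxygen; C3 follows from suprafacial addition across the diene, whose two outward substituents end cis, and is removed in step 13. The step needs closure at C3 and not at C1 or at O5 (both (3+2) outcomes); this is secured by the methyl group on C3, which makes that terminus a secondary cation centre, by the E geometry of C2=C3, which lets C3 reach C4, and by the trans disposition of the arms, for which closure at C1 would give a strained trans-fused diquinane. Slow addition of 13 to the silver salt at −78 °C with a hindered pyridine keeps unreacted 13, whose C9–O bond is allylic to an enol ether, away from the silyl triflate that is set free.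

Step 8
Reactants: 16 trans-fused hydroazulen-5-one C1 triethylsilyl enol ether
Product: 17 C5 tert-butyldimethylsilyl enol ether (C4=C5) of 16
Conditions: TBSOTf (1.5 equiv), Et3N (3 equiv), CH2Cl2, −78 → 0 °C
Reagents that add atoms: tert-butyldimethylsilyl trifluoromethanesulfonate (TBSOTf), CC(C)(C)[Si](C)(C)OS(=O)(=O)C(F)(F)F
Why: Soft enolisation with a silyl triflate and triethylamine can only go toward C4 because C6 is quaternary, and the bulky silyl enol ether both masks the C5 ketone during the C1 chemistry and serves as the substrate of the later dehydrogenation.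

Step 9
Reactants: 17 bis(enol silane)
Product: 18 C1 ketone with C5 tert-butyldimethylsilyl enol ether
Conditions: K2CO3 (0.3 equiv), MeOH/THF, 0 °C
Reagents that add atoms: none
Why: Base-catalysed methanolysis of silyl enol ethers is governed by attack at silicon, so the triethylsilyl enol ether at C1 should be cleaved well before the hindered tert-butyldimethylsilyl enol ether at C5 and the tertiary alkyl silyl ether at C9, and protonation at C2 creates no stereocentre.

Step 10
Reactants: 18 C1 ketone with C5 tert-butyldimethylsilyl enol ether
Product: 19 C1 axial alcohol (1R)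
Conditions: LiAlH4, Et2O, −78 → −30 °C; aq. KNa tartrate (KNaC4H4O6)
Reagents that add atoms: none
Why: Hydride reduction of the only ketone under substrate control, in which the face of C1 syn to the axial angular methyl on C6 (and to the C3 methyl) is shielded, so hydride should add from the face of C10–H and give the axial alcohol with oxygen cis to the angular methyl and to the C9 oxygen, which is the configuration of the target.

Step 11
Reactants: 20 vanillic acid
Product: 22 4-(tert-butyldimethylsilyloxy)-3-methoxybenzoic acid, via bis-silyl derivative 21 (not isolated)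
Conditions: TBSCl (2.5 equiv), imidazole, DMF, rt; then AcOH/THF/H2O, rt
Reagents that add atoms: tert-butyldimethylsilyl chloride (TBSCl), CC(C)(C)[Si](C)(C)Cl
Why: Silylation of both the phenol and the acid followed by selective hydrolysis of the labile silyl ester is a standard way to mask the phenol of a hydroxybenzoic acid, and no stereocentre is involved.

Step 12
Reactants: 19 C1 axial alcohol; 22 4-(tert-butyldimethylsilyloxy)-3-methoxybenzoic acid
Product: 24 C1 O-silylvanillate ester, via acid chloride 23 (not isolated)
Conditions: 22, (COCl)2, DMF (cat.), CH2Cl2, 0 °C → rt, evaporate; then 19, DMAP, pyridine, CH2Cl2, 40 °C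
Reagents that add atoms: none
Why: Esterification of a hindered secondary alcohol with an aroyl chloride under nucleophilic catalysis by 4-(dimethylamino)pyridine proceeds with retention at C1 and without strong base, which avoids migration of the C9 silyl group to the C1 oxygen.

Step 13
Reactants: 24 C1 O-silylvanillate ester
Product: 25 C3=C4 enone, silyl-protected at the phenol and at C9
Conditions: Pd(OAc)2 (1.2 equiv), DMSO, 45 °C
Reagents that add atoms: none
Why: Saegusa–Ito oxidation, in which the C5 silyl enol ether gives the palladium enolate at C4 and β-hydride elimination of the only β-hydrogen (C3–H) gives the C3=C4 enone, removing the C3 stereocentre under non-basic conditions that spare the C1 ester.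

Step 14
Reactants: 25 C3=C4 enone, silyl-protected at the phenol and at C9
Product: 26 target, (3R,3aS,4R,8aS)-3-hydroxy-6,8a-dimethyl-8-oxo-3-(propan-2-yl)-1,2,3,3a,4,5,8,8a-octahydroazulen-4-yl 4-hydroxy-3-methoxybenzoate
Conditions: TBAF, AcOH (1:1), THF, 0 °C → rt
Reagents that add atoms: none
Why: Fluoride desilylation cleaves the aryl and the tertiary alkyl silyl ether in one operation, while the acetic acid buffer prevents base-induced vinylogous elimination of the vanillate, and no stereocentre is affected.

**Compound list**

1 | (S)-(+)-terpinen-4-ol, (1S)-4-methyl-1-(propan-2-yl)cyclohex-3-en-1-ol | CC1=CC[C@](O)(C(C)C)CC1 | starting material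
2 | (S)-terpinen-4-ol triethylsilyl ether | CC1=CC[C@](O[Si](CC)(CC)CC)(C(C)C)CC1 | intermediate
3 | ozonide (1,2,4-trioxolane across the former alkene) of 2, not isolated | CC12CC[C@@](O[Si](CC)(CC)CC)(C(C)C)CC(OO1)O2 | intermediate
4 | (3S)-6-oxo-3-(propan-2-yl)-3-(triethylsilyloxy)heptanal | CC(=O)CC[C@@](O[Si](CC)(CC)CC)(C(C)C)CC=O | intermediate
5 | (E)-1-bromoprop-1-ene | C/C=C/Br | starting material
6 | (5S,8E)-7-hydroxy-5-(propan-2-yl)-5-(triethylsilyloxy)dec-8-en-2-one, both C7 epimers | CC(=O)CC[C@@](O[Si](CC)(CC)CC)(C(C)C)CC(O)/C=C/C | intermediate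
7 | 1,1-dichloroethane | CC(Cl)Cl | starting material
8 | dilithium dialkoxide of the (1,1-dichloroethyl) adduct of 6, not isolated | CC(Cl)(Cl)C(C)(O[Li])CC[C@@](O[Si](CC)(CC)CC)(C(C)C)CC(O[Li])/C=C/C | intermediate
9 | 2-chloro-2,3-dimethyloxirane carrying the chain at C3 (lithium alkoxide at C1), not isolated | CC1(Cl)OC1(C)CC[C@@](O[Si](CC)(CC)CC)(C(C)C)CC(O[Li])/C=C/C | intermediate
10 | (6S,9E)-3-chloro-8-hydroxy-3-methyl-6-(propan-2-yl)-6-(triethylsilyloxy)undec-9-en-2-one, C3 and C8 epimers | CC(=O)C(C)(Cl)CC[C@@](O[Si](CC)(CC)CC)(C(C)C)CC(O)/C=C/C | intermediate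
11 | (6S,9E)-3-chloro-3-methyl-6-(propan-2-yl)-6-(triethylsilyloxy)undec-9-ene-2,8-dione, C3 epimers | CC(=O)C(C)(Cl)CC[C@@](O[Si](CC)(CC)CC)(C(C)C)CC(=O)/C=C/C | intermediate
12 | dilithium bis-enolate of 11 (C4=C5 and C10=C1), not isolated | C=C(O[Li])C(C)(Cl)CC[C@@](O[Si](CC)(CC)CC)(C(C)C)/C=C(\O[Li])/C=C/C | intermediate
13 | open-chain bis(triethylsilyl enol ether): C4=C5(OSiEt3), C6 chloride (both epimers), C9 OSiEt3 as in 1, C10=C1(OSiEt3) with C9 cis to oxygen, C2=C3 E | C=C(O[Si](CC)(CC)CC)C(C)(Cl)CC[C@@](O[Si](CC)(CC)CC)(C(C)C)/C=C(\O[Si](CC)(CC)CC)/C=C/C | intermediate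
14 | 2-silyloxyallyl cation (C4–C5–C6) triflate, not isolated | C=C(O[Si](CC)(CC)CC)[C+](C)CC[C@@](O[Si](CC)(CC)CC)(C(C)C)/C=C(\O[Si](CC)(CC)CC)/C=C/C.[O-]S(=O)(=O)C(F)(F)F | intermediate
15 | cyclopentane with C6–C10 formed, C5 enol silane arm on C6 and silyloxy-allyl cation arm (C1–C2–C3) on C10, arms trans, triflate, not isolated | C=C(O[Si](CC)(CC)CC)[C@@]1(C)CC[C@@](O[Si](CC)(CC)CC)(C(C)C)[C@@H]1C(=[O+][Si](CC)(CC)CC)/C=C/C.[O-]S(=O)(=O)C(F)(F)F | intermediate
16 | trans-fused hydroazulen-5-one, C1=C2 triethylsilyl enol ether; C6 methyl, C9 OSiEt3 and the C10–C1 bond on one face of the five-membered ring, C10–H and isopropyl on the other; C3–H cis to C10–H | CC[Si](CC)(CC)OC1=C[C@H](C)CC(=O)[C@@]2(C)CC[C@@](O[Si](CC)(CC)CC)(C(C)C)[C@H]12 | intermediate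
17 | 16 with the C5 ketone as its C4=C5 tert-butyldimethylsilyl enol ether | CC[Si](CC)(CC)OC1=C[C@H](C)C=C(O[Si](C)(C)C(C)(C)C)[C@@]2(C)CC[C@@](O[Si](CC)(CC)CC)(C(C)C)[C@H]12 | intermediate
18 | C1 ketone, C4=C5 tert-butyldimethylsilyl enol ether, C9 OSiEt3 | O=C1C[C@H](C)C=C(O[Si](C)(C)C(C)(C)C)[C@@]2(C)CC[C@@](O[Si](CC)(CC)CC)(C(C)C)[C@H]12 | intermediate
19 | (1R) alcohol of 18, hydroxyl axial, trans to C10–H and cis to the C6 methyl | O[C@@H]1C[C@H](C)C=C(O[Si](C)(C)C(C)(C)C)[C@@]2(C)CC[C@@](O[Si](CC)(CC)CC)(C(C)C)[C@H]12 | intermediate
20 | vanillic acid | COc1cc(C(=O)O)ccc1O | starting material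
21 | tert-butyldimethylsilyl 4-(tert-butyldimethylsilyloxy)-3-methoxybenzoate, not isolated | COc1cc(C(=O)O[Si](C)(C)C(C)(C)C)ccc1O[Si](C)(C)C(C)(C)C | intermediate
22 | 4-(tert-butyldimethylsilyloxy)-3-methoxybenzoic acid | COc1cc(C(=O)O)ccc1O[Si](C)(C)C(C)(C)C | intermediate
23 | 4-(tert-butyldimethylsilyloxy)-3-methoxybenzoyl chloride, not isolated | COc1cc(C(=O)Cl)ccc1O[Si](C)(C)C(C)(C)C | intermediate
24 | C1 ester of 19 with 22 | COc1cc(C(=O)O[C@@H]2C[C@H](C)C=C(O[Si](C)(C)C(C)(C)C)[C@@]3(C)CC[C@@](O[Si](CC)(CC)CC)(C(C)C)[C@H]23)ccc1O[Si](C)(C)C(C)(C)C | intermediate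
25 | C3=C4 enone, aryl OTBS, C9 OSiEt3 | COc1cc(C(=O)O[C@@H]2CC(C)=CC(=O)[C@@]3(C)CC[C@@](O[Si](CC)(CC)CC)(C(C)C)[C@H]23)ccc1O[Si](C)(C)C(C)(C)C | intermediate
26 | (3R,3aS,4R,8aS)-3-hydroxy-6,8a-dimethyl-8-oxo-3-(propan-2-yl)-1,2,3,3a,4,5,8,8a-octahydroazulen-4-yl 4-hydroxy-3-methoxybenzoate | COc1cc(C(=O)O[C@@H]2CC(C)=CC(=O)[C@@]3(C)CC[C@@](O)(C(C)C)[C@H]23)ccc1O | target

**Step count and risks**

Total steps: 14. Longest linear sequence: 13 steps (steps 1–10 and 12–14); step 11 is a one-step side branch.

Steps most likely to fail:

1. Step 7. The cascade may stop after the first C–C bond, the intermediate cation may close at C1 or on oxygen instead of at C3, or the silyl triflate set free may ionise the allylic C9–O bond of precursor not yet consumed. The fallback sets out from 13 and comes back at 16 by making the two bonds in separate operations. Treatment of 13 with AgOCOCF3 and Na2CO3 in CH2Cl2 at −78 °C is a silver-assisted α-tert-alkylation of an enol silane, in which the trifluoroacetate counter-ion removes the O1 silyl group as soon as C10 has alkylated the cation. This should give the cyclopentyl enone enol silane F1, in which C6–C10 is formed and the C9–O bond is no longer allylic to an enol ether. An intramolecular Mukaiyama–Michael addition of the C4 enol silane to C3 of the enone (TESOTf 10 mol%, 2,6-di-tert-butylpyridine, CH2Cl2, −78 °C), with silyl transfer to O1, then closes the seven-membered ring and gives 16.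

2. Step 4. The carbenoid may deprotonate the methyl ketone instead of adding, or the chloro-oxirane may fail to rearrange cleanly with chlorine shift while the C1 alkoxide is present. The fallback sets out from 6 and comes back at 11. Wittig ethylidenation of the methyl ketone (EtPPh3Br, KN(SiMe3)2, THF, 0 °C → rt; the alkoxide is tolerated) gives the trisubstituted alkenol F2 as an E/Z mixture. Dess–Martin oxidation gives the enone alkene F3. Epoxidation of the electron-rich trisubstituted alkene (mCPBA, NaHCO3, CH2Cl2, 0 °C; the enone alkene is inert) gives the epoxy enone F4. Markovnikov opening with HCl (1 M in Et2O, CH2Cl2, −40 °C) gives the tertiary chloride with secondary alcohol, the chlorohydrin enone F5. Dess–Martin oxidation of F5 gives 11.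

3. Step 6. Deprotonation may occur at the γ-methyl group instead of the hindered C10 methylene, the C10 enolate may expel the C9 silyloxy group, or the α-chloro enolate may decompose before it is silylated. The fallback sets out from 11 and comes back at 16; it needs no enolate of the chloroketone. Soft enolisation with TESOTf (1.05 equiv) and Et3N in CH2Cl2 at −78 °C should silylate the more Lewis-basic and less hindered enone carbonyl in preference to the α-chloroketone and give the chloroketone dienol silane F6. Base-induced ionisation of the chloroketone (Et3N, LiClO4, Et2O, rt), the classical route from an α-chloroketone to an oxyallyl cation, then closes both rings and gives 16.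

**Further compounds**

F1 | step 7 | cyclopentyl enone enol silane (C6–C10 formed; C5 triethylsilyl enol ether arm on C6, (E)-crotonoyl arm on C10, arms trans) | C=C(O[Si](CC)(CC)CC)[C@@]1(C)CC[C@@](O[Si](CC)(CC)CC)(C(C)C)[C@@H]1C(=O)/C=C/C
F2 | step 4 | trisubstituted alkenol from ethylidenation of 6 (E/Z mixture, both carbinol epimers) | CC=C(C)CC[C@@](O[Si](CC)(CC)CC)(C(C)C)CC(O)/C=C/C
F3 | step 4 | enone alkene from oxidation of F2 | CC=C(C)CC[C@@](O[Si](CC)(CC)CC)(C(C)C)CC(=O)/C=C/C
F4 | step 4 | epoxy enone from F3 | CC1OC1(C)CC[C@@](O[Si](CC)(CC)CC)(C(C)C)CC(=O)/C=C/C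
F5 | step 4 | chlorohydrin enone (tertiary chloride, secondary alcohol) from F4 | CC(O)C(C)(Cl)CC[C@@](O[Si](CC)(CC)CC)(C(C)C)CC(=O)/C=C/C
F6 | step 6 | chloroketone dienol silane (free α-chloro methyl ketone, C10=C1 triethylsilyl enol ether) | CC(=O)C(C)(Cl)CC[C@@](O[Si](CC)(CC)CC)(C(C)C)/C=C(\O[Si](CC)(CC)CC)/C=C/C
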